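**Assumption:** Kuwanon C (3,8-diprenyl-5,7,2',4'-tetrahydroxyflavone) has no stereocentres, so the "single enantiomer" requirement is met trivially. The only stereocentre in the route (the carbinol in 10) is made racemic and destroyed in step 6.

## Retrosynthetic overview

1. Kuwanon C ⇐ global MOM removal from the tri-MOM 3,8-diprenylflavone.
2. C8-prenyl ⇐ Eu(III)-catalysed para-Claisen–Cope shift of a 5-O-prenyl ether (known chemistry).
3. Pyranone ring (O1–C2) and C3-prenyl bond ⇐ one step: proposed Pd(0)-catalysed O→C prenyl-transfer 6-endo cyclisation of a 2,6-bis(prenyloxy)aryl ynone (new).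
4. Ynone ⇐ C2-symmetric 4-MOMO-2,6-bis(prenyloxy)benzaldehyde + lithium acetylide of 1-ethynyl-2,4-bis(MOMO)benzene, then oxidation.
5. Ring order: A and B rings are purchased (phloroglucinaldehyde, 2,4-dihydroxybenzaldehyde); the C ring is formed in step 7. Both prenyl groups originate as O-prenyl ethers on a symmetric A ring, so regiochemistry is set by symmetry and mechanism.

## Route

**Step 1**
Reactants: 1 2,4,6-trihydroxybenzaldehyde; 2 chloromethyl methyl ether (MOMCl)
Product: 3 2,6-dihydroxy-4-(methoxymethoxy)benzaldehyde
Conditions: MOMCl (1.05 equiv), i-Pr2NEt (1.1 equiv), THF, 0 °C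
Reagents that add atoms: 2, MOMCl, COCCl
Why: Selective Williamson-type O-alkylation; the para OH is the most acidic and the only one not hydrogen-bonded to the aldehyde, so one equivalent of base and electrophile gives the symmetric 4-O-MOM ether.

**Step 2**
Reactants: 3; 4 prenyl bromide (1-bromo-3-methylbut-2-ene)
Product: 5 4-(methoxymethoxy)-2,6-bis[(3-methylbut-2-en-1-yl)oxy]benzaldehyde
Conditions: prenyl bromide (2.5 equiv), K2CO3 (3 equiv), DMF, rt → 45 °C
Reagents that add atoms: 4, prenyl bromide, CC(C)=CCBr
Why: Williamson etherification; carbonate in a polar aprotic solvent favours O- over C-alkylation, and both ortho phenols are equivalent, so no regiochemical issue arises.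

**Step 3**
Reactants: 6 2,4-dihydroxybenzaldehyde; 2 MOMCl
Product: 7 2,4-bis(methoxymethoxy)benzaldehyde
Conditions: MOMCl (3 equiv), i-Pr2NEt (4 equiv), CH2Cl2, 0 °C → rt
Reagents that add atoms: 2, MOMCl, COCCl
Why: Exhaustive MOM protection of both phenols (Williamson-type acetal formation), a standard operation on this aldehyde.

**Step 4**
Reactants: 7; 8 dimethyl (1-diazo-2-oxopropyl)phosphonate (Ohira–Bestmann reagent)
Product: 9 1-ethynyl-2,4-bis(methoxymethoxy)benzene
Conditions: 8 (1.3 equiv), K2CO3 (2 equiv), MeOH, rt
Reagents that add atoms: 8, Ohira–Bestmann reagent, COP(=O)(OC)C(=[N+]=[N-])C(C)=O (supplies the terminal alkyne carbon)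
Why: Seyferth–Gilbert homologation (Ohira–Bestmann modification) converts the aryl aldehyde into the terminal alkyne under mild base that leaves MOM ethers intact.

**Step 5**
Reactants: 9; 5
Product: 10 3-[2,4-bis(methoxymethoxy)phenyl]-1-{4-(methoxymethoxy)-2,6-bis[(3-methylbut-2-en-1-yl)oxy]phenyl}prop-2-yn-1-ol (racemic)
Conditions: 9 (1.15 equiv), n-BuLi (1.1 equiv), THF, −78 °C; then 5, −78 → 0 °C; sat. aq. NH4Cl
Reagents that add atoms: none (both partners are the listed reactants)
Why: 1,2-Addition of a lithium acetylide to an aldehyde; the small linear nucleophile tolerates the 2,6-disubstituted aldehyde, and the racemic carbinol centre is removed in the next step.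

**Step 6**
Reactants: 10
Product: 11 3-[2,4-bis(methoxymethoxy)phenyl]-1-{4-(methoxymethoxy)-2,6-bis[(3-methylbut-2-en-1-yl)oxy]phenyl}prop-2-yn-1-one
Conditions: activated MnO2 (15 equiv), CH2Cl2, rt (crude 10 used directly)
Reagents that add atoms: none
Why: Chemoselective MnO2 oxidation of a doubly activated (benzylic and propargylic) alcohol to the ynone, without touching the prenyl alkenes or MOM acetals.

**Step 7 (key step, new)**
Reactants: 11
Product: 12 2-[2,4-bis(methoxymethoxy)phenyl]-7-(methoxymethoxy)-3-(3-methylbut-2-en-1-yl)-5-[(3-methylbut-2-en-1-yl)oxy]-4H-chromen-4-one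
Conditions: Pd2(dba)3·CHCl3 (2.5 mol%), DPEphos (6 mol%), anhydrous degassed THF (0.05 M), 45 °C
Reagents that add atoms: none (isomerisation)
Why: Proposed new method: Pd(0) bound to the electron-poor ynone ionises one of the two equivalent aryl prenyl ethers (an ortho-acyl phenoxide is a competent leaving group) to a phenoxide/(η3-prenyl)Pd+ ion pair; the phenoxide then adds 6-endo to the alkyne β-carbon (favoured by Michael polarisation and by the electron-rich B-ring aryl), and the resulting C3-palladated chromone/allenolate couples with the prenyl unit at its unsubstituted CH2 terminus to form the pyranone ring and the linear C3–prenyl bond and regenerate Pd(0); the closest known reaction types are the Pd(0)-catalysed O→C allyl-migration cyclisation of allyl o-alkynylphenyl ethers to 3-allylbenzofurans (and the analogous aminopalladation–allylation to 3-allylindoles) and Tsuji–Trost allylation of enolates, none of which has been shown for the 6-endo ynone-to-flavone manifold with a migrating prenyl group.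

**Step 8**
Reactants: 12
Product: 13 2-[2,4-bis(methoxymethoxy)phenyl]-5-hydroxy-7-(methoxymethoxy)-3,8-bis(3-methylbut-2-en-1-yl)-4H-chromen-4-one
Conditions: Eu(fod)3 (10 mol%), NaHCO3 (1 equiv), PhCl, 85 °C
Reagents that add atoms: none (isomerisation)
Why: Eu(III)-catalysed tandem aromatic Claisen–Cope (para-Claisen) rearrangement; chelation of Eu to C4=O/5-O triggers the [3,3] shift to C6 (1,1-dimethylallyl dienone), a second [3,3] shift relays the group to C8 as the linear prenyl, and tautomerisation gives the chelated 5-OH.

**Step 9**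
Reactants: 13
Product: 14 Kuwanon C, 2-(2,4-dihydroxyphenyl)-5,7-dihydroxy-3,8-bis(3-methylbut-2-en-1-yl)-4H-chromen-4-one
Conditions: 3 M aq. HCl–MeOH (1:5), 45 °C, stopped at full conversion
Reagents that add atoms: none
Why: Acid-catalysed acetal hydrolysis removes the three aryl MOM ethers; mild temperature and short contact time limit acid-promoted chroman formation between the 8-prenyl group and the 7-OH.

## Compound list

1 | 2,4,6-trihydroxybenzaldehyde | O=Cc1c(O)cc(O)cc1O | starting material
2 | chloromethyl methyl ether (MOMCl) | COCCl | starting material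
3 | 2,6-dihydroxy-4-(methoxymethoxy)benzaldehyde | O=Cc1c(O)cc(OCOC)cc1O | intermediate
4 | prenyl bromide | CC(C)=CCBr | starting material
5 | 4-(methoxymethoxy)-2,6-bis(prenyloxy)benzaldehyde | O=Cc1c(OCC=C(C)C)cc(OCOC)cc1OCC=C(C)C | intermediate
6 | 2,4-dihydroxybenzaldehyde | O=Cc1ccc(O)cc1O | starting material
7 | 2,4-bis(methoxymethoxy)benzaldehyde | O=Cc1ccc(OCOC)cc1OCOC | intermediate
8 | dimethyl (1-diazo-2-oxopropyl)phosphonate | COP(=O)(OC)C(=[N+]=[N-])C(C)=O | starting material
9 | 1-ethynyl-2,4-bis(methoxymethoxy)benzene | C#Cc1ccc(OCOC)cc1OCOC | intermediate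
10 | racemic propargylic alcohol (A-ring aryl carbinol, B-ring aryl alkyne) | OC(C#Cc1ccc(OCOC)cc1OCOC)c1c(OCC=C(C)C)cc(OCOC)cc1OCC=C(C)C | intermediate
11 | aryl ynone | O=C(C#Cc1ccc(OCOC)cc1OCOC)c1c(OCC=C(C)C)cc(OCOC)cc1OCC=C(C)C | intermediate
12 | 3-prenyl-5-prenyloxy-7,2',4'-tris(MOMO)flavone | CC(C)=CCc1c(-c2ccc(OCOC)cc2OCOC)oc2cc(OCOC)cc(OCC=C(C)C)c2c1=O | intermediate
13 | 5-hydroxy-3,8-diprenyl-7,2',4'-tris(MOMO)flavone | CC(C)=CCc1c(-c2ccc(OCOC)cc2OCOC)oc2c(CC=C(C)C)c(OCOC)cc(O)c2c1=O | intermediate
14 | Kuwanon C | CC(C)=CCc1c(-c2ccc(O)cc2O)oc2c(CC=C(C)C)c(O)cc(O)c2c1=O | target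

## Summary

Total step count: 9.
Longest linear sequence: 7 steps (1 → 2 → 5 → 6 → 7 → 8 → 9; the B-ring branch 3 → 4 → 5 → … is also 7).

**Three steps most likely to fail**

1. **Step 7 (proposed new Pd(0) prenyl-transfer cyclisation).**
   - Risks: 5-exo closure to an aurone-type product; loss of the prenyl group as isoprene to give the 3-H flavone; branched (1,1-dimethylallyl) coupling; ionisation of the remaining 5-O-prenyl ether in the product.
   - Fallback (known chemistry): close the ring without the transfer, using Pd(PPh3)4/morpholine de-prenylation of 11 with amine-mediated 6-endo oxa-Michael closure to the 3-unsubstituted 5-prenyloxyflavone (re-prenylating the 5-OH with prenyl bromide/K2CO3 if it is also cleaved). Then install the C3-prenyl by C3-lithiation/iodination (LDA, −78 °C; I2) and Stille coupling with tributyl(3-methylbut-2-enyl)stannane to reach 12.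

2. **Step 8 (Eu(fod)3 para-Claisen–Cope).**
   - Risks: the rearrangement may stop at the 6-(1,1-dimethylallyl)-5-hydroxy isomer or give 6/8 mixtures.
   - Fallback: install the C8-prenyl at the start instead. C-prenylate 2,4,6-trihydroxybenzaldehyde (prenyl bromide, DBU), protect the 4- and 6-OH as MOM ethers, and O-prenylate the remaining 2-OH flanked by the C-prenyl group. The same acetylide/oxidation/cyclisation sequence then gives the 3,8-diprenyl-tetra-MOM flavone directly, with no rearrangement step.

3. **Step 9 (global MOM removal).**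
   - Risks: acid-induced cyclisation of the 8-prenyl group onto the 7-OH (chroman), or addition of HCl/MeOH across the prenyl alkenes.
   - Fallback: change the protecting-group strategy to silyl ethers (TIPS on the 7-, 2'- and 4'-oxygens; O-prenylation of the A ring under neutral Mitsunobu conditions with prenol; B-ring alkyne from 4-bromoresorcinol bis-TIPS ether by Sonogashira coupling with TMS-acetylene). The final deprotection is then fluoride-mediated (TBAF/AcOH, THF, 0 °C) and fully non-acidic.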